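**Retrosynthetic overview**
- The ten-membered ring is closed last, at C6–C7, by intramolecular allylation of a tethered enal with a 3-(bromomethyl)butenolide; this sets C6 and C7 from C8.
- The butenolide (lactone ring, formed first) comes from ring-closing metathesis of a C8 allylic 2-(bromomethyl)acrylate.
- The C8–O bond and its configuration, the only externally controlled stereocentre, come from an enantioselective allylic C–H acyloxylation of a terminal olefin (key step, proposed new method).
- The acyclic triene is assembled at C1–C2 by B-alkyl Suzuki coupling of a (Z)-vinyl iodide with a dienol.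
- The vinyl iodide comes from propargyl alcohol by carbomagnesiation/iodination, and the dienol from but-2-yne-1,4-diol by trans-hydrostannation/Stille vinylation; both steps fix the alkene geometries.

Assumption: atom labels C1–C15 follow germacrane numbering of the target (lactone carbonyl C12 with its oxygen on C8, exocyclic methylene C13, hydroxyl on C6, acetoxymethyl carbons C14 on C10 and C15 on C4); the target is (6R,7S,8S) with C9 trans to C2 across C1=C10 and C3 cis to C6 across C4=C5.

**Step 1**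
Reactants: 1 prop-2-yn-1-ol; 2 but-3-en-1-ylmagnesium bromide
Product: 4 (Z)-2-(but-3-en-1-yl)-3-iodoprop-2-en-1-ol, via alkenylmagnesium alkoxide 3 (not isolated)
Conditions: 2 (2.5 equiv), CuI (10 mol%), Et2O, 0 °C to rt, 16 h; then I2 (1.5 equiv), −50 to 0 °C; aq. NH4Cl
Reagents that add atoms: iodine, II
Why: Copper-catalysed anti-carbomagnesiation of a propargylic alkoxide puts the butenyl group on C10 and magnesium on C1 in a five-membered chelate, so iodinolysis with retention gives only the iodide cis to CH2OH, which fixes the C1=C10 geometry.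

**Step 2**
Reactants: 5 but-2-yne-1,4-diol
Product: 6 4-[(tert-butyldimethylsilyl)oxy]but-2-yn-1-ol
Conditions: NaH (1.0 equiv), THF, 0 °C; TBSCl (1.0 equiv), rt
Reagents that add atoms: tert-butyldimethylsilyl chloride, C[Si](C)(Cl)C(C)(C)C
Why: Monosilylation of a symmetric diol through its sparingly soluble monosodium alkoxide differentiates the future C6 oxygen (silylated) from the future C15 oxygen (free); no stereocentre is formed.

**Step 3**
Reactants: 6 4-[(tert-butyldimethylsilyl)oxy]but-2-yn-1-ol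
Product: 7 (2Z)-4-[(tert-butyldimethylsilyl)oxy]-2-(tributylstannyl)but-2-en-1-ol
Conditions: Bu3SnH (1.1 equiv), [Cp*RuCl]4 (1.25 mol%), CH2Cl2, rt
Reagents that add atoms: tributyltin hydride, CCCC[SnH](CCCC)CCCC
Why: Hydroxyl-directed ruthenium-catalysed trans-hydrostannation delivers tin to the alkyne carbon next to the free OH (C4) and hydrogen anti to it on C5, so C6 is cis to tin and the C4=C5 geometry is fixed.

**Step 4**
Reactants: 7 (2Z)-4-[(tert-butyldimethylsilyl)oxy]-2-(tributylstannyl)but-2-en-1-ol; 8 bromoethene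
Product: 9 (2E)-2-{2-[(tert-butyldimethylsilyl)oxy]ethylidene}but-3-en-1-ol
Conditions: 8 (3 equiv, 1 M in THF), Pd(PPh3)4 (5 mol%), CuI (20 mol%), CsF (2 equiv), DMF, 40 °C, sealed tube
Reagents that add atoms: none
Why: Copper- and fluoride-accelerated Stille coupling replaces tin by the vinyl group (C3 and C2) with retention, so C3 stays cis to C6.

**Step 5**
Reactants: 9 (2E)-2-{2-[(tert-butyldimethylsilyl)oxy]ethylidene}but-3-en-1-ol; 4 (Z)-2-(but-3-en-1-yl)-3-iodoprop-2-en-1-ol
Product: 11 (2Z,6E)-2-(but-3-en-1-yl)-8-[(tert-butyldimethylsilyl)oxy]-6-(hydroxymethyl)octa-2,6-dien-1-ol, via B-alkyl-9-BBN borane 10 (not isolated)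
Conditions: 9-BBN dimer (1.1 equiv), THF, 0 °C to rt; then 3 M aq. Cs2CO3 (quenches excess B–H), 4 (1.2 equiv), PdCl2(dppf) (5 mol%), AsPh3 (5 mol%), DMF, rt
Reagents that add atoms: none
Why: 9-BBN hydroborates only the monosubstituted vinyl terminus of the diene (boron on C2), and B-alkyl Suzuki–Miyaura coupling with the vinyl iodide forms C1–C2 with retention of both alkene geometries.

**Step 6**
Reactants: 11 (2Z,6E)-2-(but-3-en-1-yl)-8-[(tert-butyldimethylsilyl)oxy]-6-(hydroxymethyl)octa-2,6-dien-1-ol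
Product: 12 [(2Z,6E)-6-(acetoxymethyl)-2-(but-3-en-1-yl)-8-[(tert-butyldimethylsilyl)oxy]octa-2,6-dien-1-yl] acetate
Conditions: Ac2O (3 equiv), pyridine, DMAP (cat.), CH2Cl2, 0 °C to rt
Reagents that add atoms: acetic anhydride, CC(=O)OC(C)=O
Why: Standard DMAP-catalysed acetylation of the two free primary allylic alcohols (C14 and C15) while C6 stays silylated.

**Step 7**
Reactants: 12 [(2Z,6E)-6-(acetoxymethyl)-2-(but-3-en-1-yl)-8-[(tert-butyldimethylsilyl)oxy]octa-2,6-dien-1-yl] acetate; 13 2-(bromomethyl)prop-2-enoic acid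
Product: 14 (3S,5Z,9E)-5,9-bis(acetoxymethyl)-11-[(tert-butyldimethylsilyl)oxy]undeca-1,5,9-trien-3-yl 2-(bromomethyl)prop-2-enoate
Conditions: 13 (2 equiv), Pd(OAc)2 (10 mol%), chiral aryl sulfoxide–oxazoline ligand 4-tert-butyl-2-[2-(p-tolylsulfinyl)phenyl]-4,5-dihydrooxazole (12 mol%, stereoisomer giving the (S)-ester), 2,6-dimethyl-1,4-benzoquinone (1.5 equiv), toluene, 40 °C
Reagents that add atoms: none
Why: Proposed new method: an intermolecular, branch- and enantioselective allylic C–H acyloxylation in which the electrophilic divalent palladium–sulfoxide catalyst binds only the monosubstituted olefin and cleaves the allylic C8–H bond, the resulting π-allylpalladium carboxylate of 13 undergoes quinone-promoted inner-sphere C–O reductive elimination at the internal allyl carbon, and the oxazoline substituent differentiates the two allyl faces to set (S)-C8 (ligand enantiomer chosen by screening both); the closest known reactions are the racemic branch-selective allylic C–H esterification with Pd(OAc)2/bis-sulfoxide/benzoquinone and the intramolecular asymmetric allylic C–H oxidation with Pd(OAc)2/sulfoxide–oxazoline catalysts, and what is new is intermolecular enantiocontrol on a polyene with an allyl-bromide-bearing acid.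

**Step 8**
Reactants: 14 (3S,5Z,9E)-5,9-bis(acetoxymethyl)-11-[(tert-butyldimethylsilyl)oxy]undeca-1,5,9-trien-3-yl 2-(bromomethyl)prop-2-enoate
Product: 15 (5S)-5-[(2Z,6E)-2,6-bis(acetoxymethyl)-8-[(tert-butyldimethylsilyl)oxy]octa-2,6-dien-1-yl]-3-(bromomethyl)furan-2(5H)-one
Conditions: second-generation Grubbs catalyst RuCl2(=CHPh)(PCy3)(H2IMes) (5 mol%), toluene (5 mM), 80 °C
Reagents that add atoms: none
Why: Ring-closing metathesis between the vinyl group on C8 and the 1,1-disubstituted acrylate forms the five-membered butenolide (C7=C11) with loss of ethene; the trisubstituted chain alkenes are inert and C8 is untouched.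

**Step 9**
Reactants: 15 (5S)-5-[(2Z,6E)-2,6-bis(acetoxymethyl)-8-[(tert-butyldimethylsilyl)oxy]octa-2,6-dien-1-yl]-3-(bromomethyl)furan-2(5H)-one
Product: 16 (5S)-5-[(2Z,6E)-2,6-bis(acetoxymethyl)-8-hydroxyocta-2,6-dien-1-yl]-3-(bromomethyl)furan-2(5H)-one
Conditions: 48% aq. HF, MeCN, 0 °C
Reagents that add atoms: none
Why: Amine-free acidic fluoride desilylation of the primary allylic silyl ether spares the allylic bromide, the acetates and the lactone.

**Step 10**
Reactants: 16 (5S)-5-[(2Z,6E)-2,6-bis(acetoxymethyl)-8-hydroxyocta-2,6-dien-1-yl]-3-(bromomethyl)furan-2(5H)-one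
Product: 17 (5S)-5-[(2Z,6E)-2,6-bis(acetoxymethyl)-8-oxoocta-2,6-dien-1-yl]-3-(bromomethyl)furan-2(5H)-one
Conditions: MnO2 (20 equiv), CH2Cl2, rt
Reagents that add atoms: none
Why: Neutral allylic oxidation with MnO2 gives the enal without isomerising the C4=C5 bond (formyl stays cis to C3, as in nerol-to-neral oxidations).

**Step 11**
Reactants: 17 (5S)-5-[(2Z,6E)-2,6-bis(acetoxymethyl)-8-oxoocta-2,6-dien-1-yl]-3-(bromomethyl)furan-2(5H)-one
Product: 19 target (6R,7S,8S)-14,15-diacetoxy-6-hydroxygermacra-1(10),4,11(13)-trien-12,8-olide, via allylchromium dichloride 18 (not isolated)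
Conditions: CrCl2 (8 equiv), DMF/THF, rt, syringe-pump addition of 17 over 12 h (final 2 mM); aq. NH4Cl (pH 6–7) work-up
Reagents that add atoms: none
Why: Intramolecular chromium-mediated Barbier (Nozaki–Hiyama) allylation in which the allylchromium adds through its γ-carbon C7 in a chair six-membered transition state, on the face of the butenolide opposite to the C9 substituent (7,8-trans, C7 S) and with the enal chain equatorial (6,7-anti, C6 R), closing the ten-membered ring and unveiling the exocyclic methylene.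

**Compound list**
1 | prop-2-yn-1-ol | C#CCO | starting material
2 | but-3-en-1-ylmagnesium bromide | C=CCC[Mg]Br | starting material
3 | bromomagnesium (Z)-3-(bromomagnesio)-2-(but-3-en-1-yl)prop-2-en-1-olate (Mg on C1 cis to CH2O) | C=CCC/C(CO[Mg]Br)=C/[Mg]Br | intermediate
4 | (Z)-2-(but-3-en-1-yl)-3-iodoprop-2-en-1-ol | C=CCC/C(CO)=C/I | intermediate
5 | but-2-yne-1,4-diol | OCC#CCO | starting material
6 | 4-[(tert-butyldimethylsilyl)oxy]but-2-yn-1-ol | OCC#CCO[Si](C)(C)C(C)(C)C | intermediate
7 | (2Z)-4-[(tert-butyldimethylsilyl)oxy]-2-(tributylstannyl)but-2-en-1-ol | OC/C([Sn](CCCC)(CCCC)CCCC)=C/CO[Si](C)(C)C(C)(C)C | intermediate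
8 | bromoethene | C=CBr | starting material
9 | (2E)-2-{2-[(tert-butyldimethylsilyl)oxy]ethylidene}but-3-en-1-ol | OC/C(C=C)=C/CO[Si](C)(C)C(C)(C)C | intermediate
10 | 9-[(3E)-5-[(tert-butyldimethylsilyl)oxy]-3-{[(9-borabicyclo[3.3.1]nonan-9-yl)oxy]methyl}pent-3-en-1-yl]-9-borabicyclo[3.3.1]nonane | CC(C)(C)[Si](C)(C)OC/C=C(/COB1C2CCCC1CCC2)CCB1C2CCCC1CCC2 | intermediate
11 | (2Z,6E)-2-(but-3-en-1-yl)-8-[(tert-butyldimethylsilyl)oxy]-6-(hydroxymethyl)octa-2,6-dien-1-ol | C=CCC/C(CO)=C/CC/C(CO)=C\CO[Si](C)(C)C(C)(C)C | intermediate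
12 | [(2Z,6E)-6-(acetoxymethyl)-2-(but-3-en-1-yl)-8-[(tert-butyldimethylsilyl)oxy]octa-2,6-dien-1-yl] acetate | C=CCC/C(COC(C)=O)=C/CC/C(COC(C)=O)=C\CO[Si](C)(C)C(C)(C)C | intermediate
13 | 2-(bromomethyl)prop-2-enoic acid | C=C(CBr)C(=O)O | starting material
14 | (3S,5Z,9E)-5,9-bis(acetoxymethyl)-11-[(tert-butyldimethylsilyl)oxy]undeca-1,5,9-trien-3-yl 2-(bromomethyl)prop-2-enoate | C=C[C@@H](OC(=O)C(=C)CBr)C/C(COC(C)=O)=C/CC/C(COC(C)=O)=C\CO[Si](C)(C)C(C)(C)C | intermediate
15 | (5S)-5-[(2Z,6E)-2,6-bis(acetoxymethyl)-8-[(tert-butyldimethylsilyl)oxy]octa-2,6-dien-1-yl]-3-(bromomethyl)furan-2(5H)-one | BrCC1=C[C@@H](OC1=O)C/C(COC(C)=O)=C/CC/C(COC(C)=O)=C\CO[Si](C)(C)C(C)(C)C | intermediate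
16 | (5S)-5-[(2Z,6E)-2,6-bis(acetoxymethyl)-8-hydroxyocta-2,6-dien-1-yl]-3-(bromomethyl)furan-2(5H)-one | BrCC1=C[C@@H](OC1=O)C/C(COC(C)=O)=C/CC/C(COC(C)=O)=C\CO | intermediate
17 | (5S)-5-[(2Z,6E)-2,6-bis(acetoxymethyl)-8-oxoocta-2,6-dien-1-yl]-3-(bromomethyl)furan-2(5H)-one (formyl cis to C3) | BrCC1=C[C@@H](OC1=O)C/C(COC(C)=O)=C/CC/C(COC(C)=O)=C\C=O | intermediate
18 | {(5S)-5-[(2Z,6E)-2,6-bis(acetoxymethyl)-8-oxoocta-2,6-dien-1-yl]-2-oxo-2,5-dihydrofuran-3-yl}methylchromium dichloride | Cl[Cr](Cl)CC1=C[C@@H](OC1=O)C/C(COC(C)=O)=C/CC/C(COC(C)=O)=C\C=O | intermediate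
19 | CNP0594234.1, [(3aS,4R,5E,9Z,11aS)-4-hydroxy-3-methylidene-2-oxo-2,3,3a,4,7,8,11,11a-octahydrocyclodeca[b]furan-6,10-diyl]bis(methylene) diacetate | C=C1C(=O)O[C@H]2C/C(COC(C)=O)=C/CC/C(COC(C)=O)=C\[C@@H](O)[C@H]12 | target

**Step count**
Total: 11 steps. Longest linear sequence: 10 steps (steps 2–11, from but-2-yne-1,4-diol); step 1 is a one-step side branch.

**Three steps most likely to fail**

Step 7 (new allylic C–H acyloxylation). The risks are the level of enantiocontrol, the branched/linear ratio, and survival of the allylic bromide of 13 next to transient zerovalent palladium. The fallback uses known reactions, sets out from 12 and comes back at 14. Linear-selective allylic C–H acetoxylation of the terminal olefin (Pd(OAc)2, 1,4-benzoquinone, DMSO/AcOH, 40 °C) moves the double bond to C7=C8 and gives the primary (2E)-allylic triacetate F1. Iridium-catalysed asymmetric allylic substitution ([Ir(cod)Cl]2, chiral phosphoramidite, KHCO3 as hydroxide equivalent) should ionise only this unhindered monosubstituted allyl acetate, the two 2-substituted allylic acetates being inert, and places oxygen on the internal carbon to give the branched (3S)-allylic alcohol F2. Steglich esterification of F2 with 13 (N,N'-diisopropylcarbodiimide, catalytic DMAP, CH2Cl2, −20 °C) gives 14.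

Step 11 (macrocyclising Barbier allylation). The risks are oligomerisation, the 6,7-anti/7,8-trans selectivity, which is argued from the chair model and from intermolecular precedent rather than proven for this ring, and translactonisation of the product to the C6 oxygen under basic work-up. The fallback replaces the reductive organochromium chemistry by a closed-shell allylboration of an isolable reagent; it sets out from 16 and comes back at 19. Phosphine-free borylation of the allylic bromide (Pd2(dba)3, B2pin2, THF, rt; the allylic acetates are not ionised without phosphine) gives the primary allylboronate alcohol F5. MnO2 oxidation under dilution gives the enal allylboronate F6. F6 is cyclised at 2 mM by Sc(OTf)3-catalysed (or thermal) intramolecular allylboration through the same chair transition state, and hydrolytic work-up gives 19.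

Step 8 (ring-closing metathesis of a 2-(bromomethyl)acrylate in a polyene). The risks are slow turnover at the hindered, bromine-bearing acrylate and catalyst decomposition. The fallback brings the bromide in after ring closure; it sets out from 12 and comes back at 15. The step 7 reaction is run with 2-(hydroxymethyl)prop-2-enoic acid in place of 13 to give the (3S)-allylic 2-(hydroxymethyl)acrylate F3. Ring-closing metathesis of this bromine-free acrylate (same ruthenium catalyst) gives the 3-(hydroxymethyl)butenolide F4. Appel bromination of its only free hydroxyl (CBr4, PPh3, CH2Cl2, 0 °C) gives 15.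

**Further compounds**
F1 | step 7 | [(2E,5Z,9E)-5,9-bis(acetoxymethyl)-11-[(tert-butyldimethylsilyl)oxy]undeca-2,5,9-trien-1-yl] acetate | CC(=O)OC/C=C/C/C(COC(C)=O)=C/CC/C(COC(C)=O)=C\CO[Si](C)(C)C(C)(C)C
F2 | step 7 | (3S,5Z,9E)-5,9-bis(acetoxymethyl)-11-[(tert-butyldimethylsilyl)oxy]undeca-1,5,9-trien-3-ol | C=C[C@@H](O)C/C(COC(C)=O)=C/CC/C(COC(C)=O)=C\CO[Si](C)(C)C(C)(C)C
F3 | step 8 | (3S,5Z,9E)-5,9-bis(acetoxymethyl)-11-[(tert-butyldimethylsilyl)oxy]undeca-1,5,9-trien-3-yl 2-(hydroxymethyl)prop-2-enoate | C=C[C@@H](OC(=O)C(=C)CO)C/C(COC(C)=O)=C/CC/C(COC(C)=O)=C\CO[Si](C)(C)C(C)(C)C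
F4 | step 8 | (5S)-5-[(2Z,6E)-2,6-bis(acetoxymethyl)-8-[(tert-butyldimethylsilyl)oxy]octa-2,6-dien-1-yl]-3-(hydroxymethyl)furan-2(5H)-one | OCC1=C[C@@H](OC1=O)C/C(COC(C)=O)=C/CC/C(COC(C)=O)=C\CO[Si](C)(C)C(C)(C)C
F5 | step 11 | (5S)-5-[(2Z,6E)-2,6-bis(acetoxymethyl)-8-hydroxyocta-2,6-dien-1-yl]-3-[(4,4,5,5-tetramethyl-1,3,2-dioxaborolan-2-yl)methyl]furan-2(5H)-one | CC1(C)OB(CC2=C[C@@H](OC2=O)C/C(COC(C)=O)=C/CC/C(COC(C)=O)=C\CO)OC1(C)C
F6 | step 11 | (5S)-5-[(2Z,6E)-2,6-bis(acetoxymethyl)-8-oxoocta-2,6-dien-1-yl]-3-[(4,4,5,5-tetramethyl-1,3,2-dioxaborolan-2-yl)methyl]furan-2(5H)-one | CC1(C)OB(CC2=C[C@@H](OC2=O)C/C(COC(C)=O)=C/CC/C(COC(C)=O)=C\C=O)OC1(C)C
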